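**Retrosynthetic overview**

1. The target is 2-methyl-1,4-naphthoquinone carrying a C40 chain with six E-trisubstituted alkenes, one (R)-methyl centre at C27′ and a terminal isopropylidene. No ring is formed in the route: the naphthalene bicycle comes intact from menadione, is carried as its 1,4-dimethyl ether, and the quinone ring is regenerated by oxidation in the last step.
2. Key disconnection: C20′–C21′, the central σ-bond of the 1,5-diene C18′=C19′–C20′–C21′–C22′=C23′. Both carbons are allylic methylenes, so C21′ can serve as an α-selective allylbarium nucleophile and C20′ as a primary allylic bromide; the union is direct and leaves no activating group to remove.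
3. C15 half (C21′–C32′): (S)-citronellyl bromide supplies C27′; a propargyl unit and a Negishi carboalumination build the E-C22′=C23′ alkene.
4. C38 half (ring + C1′–C20′): menadione → aryl bromide → Cu-catalysed aryl Grignard coupling with (2E,6E)-farnesyl bromide → ω-oxidation/bromination → sulfone-carbanion alkylation with an 8-silyloxygeranyl sulfone → Pd-hydride desulfonylation → ω-bromide.
5. End game: the allyl–allyl union, then oxidative demethylation to the quinone.

Key step: step 16

Remark: side-chain carbons are numbered C1′ (CH2 on the ring) to C32′. The (27R) centre has the spatial arrangement of (S)-citronellyl bromide; the descriptor changes only because chain extension inverts the CIP priorities. Compounds 1, 2, 10, 14 and 18 are assumed to be purchased as single isomers.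

**Route**

Step 1
Reactants: 1 (S)-citronellyl bromide [(S)-8-bromo-2,6-dimethyloct-2-ene]; 2 1-(trimethylsilyl)propyne
Product: 5 (R)-6,10-dimethylundec-9-en-1-yne, via 3-lithio-1-(trimethylsilyl)propyne 3 (not isolated), via the C-silyl alkyne 4 (not isolated)
Conditions: 2, n-BuLi, THF, −78 → −20 °C; 1, −78 °C → rt; then K2CO3, MeOH, rt
Reagents that add atoms: none
Why: Propargylic lithiation of the silyl-capped propyne and SN2 alkylation by the primary bromide (the silyl cap should steer attack to the propargyl terminus), followed by in-flask methanolytic protodesilylation; the stereocentre of 1 is not involved and becomes C6 of 5.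

Step 2
Reactants: 5 (R)-6,10-dimethylundec-9-en-1-yne
Product: 8 (2E,7R)-3,7,11-trimethyldodeca-2,10-dien-1-ol, via the alkenyldimethylalane 6 (not isolated), via the lithium alkenylalanate 7 (not isolated)
Conditions: Me3Al, Cp2ZrCl2 (cat.), CH2Cl2, 0 °C → rt; evaporate, hexane; n-BuLi, THF, −78 → 0 °C; (CH2O)n, rt; aq. Rochelle salt
Reagents that add atoms: trimethylaluminium C[Al](C)C; formaldehyde (as paraformaldehyde) C=O
Why: Negishi carboalumination should add methyl and aluminium syn across the terminal alkyne with aluminium at the terminus, and hydroxymethylation of the alanate proceeds with retention, which fixes the 2E geometry; the remote trisubstituted alkene is inert to methylalumination.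

Step 3
Reactants: 8 (2E,7R)-3,7,11-trimethyldodeca-2,10-dien-1-ol
Product: 9 (2E,7R)-1-chloro-3,7,11-trimethyldodeca-2,10-diene
Conditions: PPh3, CCl4, reflux
Reagents that add atoms: carbon tetrachloride ClC(Cl)(Cl)Cl
Why: Appel chlorination should convert the primary allylic alcohol into the chloride by SN2 displacement of the alkoxyphosphonium ion, without allylic transposition or E/Z loss, as for geranyl chloride.

Step 4
Reactants: 10 geranyl bromide [(2E)-1-bromo-3,7-dimethylocta-2,6-diene]
Product: 11 geranyl phenyl sulfone [(2E)-3,7-dimethyl-1-(phenylsulfonyl)octa-2,6-diene]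
Conditions: PhSO2Na, DMF, rt
Reagents that add atoms: sodium benzenesulfinate [Na+].[O-]S(=O)c1ccccc1
Why: S-alkylation of the sulfinate by the primary allylic bromide (SN2) should give the allylic sulfone with the 2E alkene unchanged.

Step 5
Reactants: 11 geranyl phenyl sulfone
Product: 12 (2E,6E)-2,6-dimethyl-8-(phenylsulfonyl)octa-2,6-dien-1-ol
Conditions: SeO2 (cat.), t-BuOOH, salicylic acid (cat.), CH2Cl2, 0 °C → rt
Reagents that add atoms: selenium dioxide O=[Se]=O (catalytic oxygen-transfer agent); tert-butyl hydroperoxide CC(C)(C)OO (terminal oxygen source)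
Why: SeO2/t-BuOOH allylic oxidation (Riley type, ene reaction then [2,3]-shift) should hydroxylate the E-methyl of the terminal isopropylidene, because the other alkene is deactivated by the allylic sulfone.

Step 6
Reactants: 12 (2E,6E)-2,6-dimethyl-8-(phenylsulfonyl)octa-2,6-dien-1-ol
Product: 13 tert-butyl{[(2E,6E)-2,6-dimethyl-8-(phenylsulfonyl)octa-2,6-dien-1-yl]oxy}dimethylsilane
Conditions: TBSCl, imidazole, DMF, rt
Reagents that add atoms: tert-butyldimethylsilyl chloride CC(C)(C)[Si](C)(C)Cl
Why: Standard imidazole-promoted silylation masks the primary allylic alcohol so that only the sulfonyl α-CH2 is deprotonated in step 12.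

Step 7
Reactants: 14 menadione (2-methylnaphthalene-1,4-dione)
Product: 16 1,4-dimethoxy-2-methylnaphthalene, via menadiol 15 (not isolated)
Conditions: Na2S2O4, THF/H2O, Bu4NBr (cat.), rt, N2; then KOH, Me2SO4, rt
Reagents that add atoms: dimethyl sulfate COS(=O)(=O)OC
Why: Dithionite reduction to the hydroquinone and in-flask phase-transfer O-methylation (reductive methylation) should give the bis-ether, the quinone surrogate that tolerates organometallic steps.

Step 8
Reactants: 16 1,4-dimethoxy-2-methylnaphthalene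
Product: 17 2-bromo-1,4-dimethoxy-3-methylnaphthalene
Conditions: Br2, CH2Cl2, 0 °C, dark
Reagents that add atoms: bromine BrBr
Why: Electrophilic aromatic bromination should occur at C3, the only free position of the doubly alkoxy-activated ring.

Step 9
Reactants: 17 2-bromo-1,4-dimethoxy-3-methylnaphthalene; 18 (2E,6E)-farnesyl bromide
Product: 20 1,4-dimethoxy-2-methyl-3-[(2E,6E)-3,7,11-trimethyldodeca-2,6,10-trien-1-yl]naphthalene, via the arylmagnesium bromide 19 (not isolated)
Conditions: Mg, THF, 45 °C; then CuBr·SMe2 (5 mol %), 18, THF, −20 °C → rt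
Reagents that add atoms: none
Why: Copper-catalysed aryl Grignard allylation should take place at the primary α-carbon of the prenyl-type bromide (γ-attack would create a quaternary benzylic carbon) and retain the 2E geometry.

Step 10
Reactants: 20 1,4-dimethoxy-2-methyl-3-[(2E,6E)-3,7,11-trimethyldodeca-2,6,10-trien-1-yl]naphthalene
Product: 21 (2E,6E,10E)-12-(1,4-dimethoxy-3-methylnaphthalen-2-yl)-2,6,10-trimethyldodeca-2,6,10-trien-1-ol
Conditions: SeO2 (cat.), t-BuOOH, salicylic acid (cat.), CH2Cl2, 0 °C, stopped at partial conversion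
Reagents that add atoms: selenium dioxide O=[Se]=O (catalytic oxygen-transfer agent); tert-butyl hydroperoxide CC(C)(C)OO (terminal oxygen source)
Why: SeO2/t-BuOOH allylic oxidation should favour the E-methyl of the terminal isopropylidene, the least hindered and most electron-rich ene partner of a polyprenyl chain, and give the E-allylic alcohol.

Step 11
Reactants: 21 (2E,6E,10E)-12-(1,4-dimethoxy-3-methylnaphthalen-2-yl)-2,6,10-trimethyldodeca-2,6,10-trien-1-ol
Product: 22 2-[(2E,6E,10E)-12-bromo-3,7,11-trimethyldodeca-2,6,10-trien-1-yl]-1,4-dimethoxy-3-methylnaphthalene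
Conditions: CBr4, PPh3, CH2Cl2, 0 °C
Reagents that add atoms: carbon tetrabromide BrC(Br)(Br)Br
Why: Appel bromination of the primary allylic alcohol under neutral conditions should give the E-allylic bromide without transposition and leave the aryl ethers and alkenes untouched.

Step 12
Reactants: 13 tert-butyl{[(2E,6E)-2,6-dimethyl-8-(phenylsulfonyl)octa-2,6-dien-1-yl]oxy}dimethylsilane; 22 2-[(2E,6E,10E)-12-bromo-3,7,11-trimethyldodeca-2,6,10-trien-1-yl]-1,4-dimethoxy-3-methylnaphthalene
Product: 24 tert-butyl{[(2E,6E,10E,14E,18E)-20-(1,4-dimethoxy-3-methylnaphthalen-2-yl)-2,6,10,14,18-pentamethyl-8-(phenylsulfonyl)icosa-2,6,10,14,18-pentaen-1-yl]oxy}dimethylsilane (racemic at C8), via the α-lithio sulfone 23 (not isolated)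
Conditions: 13, n-BuLi, THF, −78 °C; then 22, −78 → −20 °C
Reagents that add atoms: none
Why: Alkylation of the allylic sulfonyl carbanion by the primary allylic bromide (sulfone-carbanion alkylation, α-selective, both alkene geometries retained) should form C12′–C13′; the sulfonyl-bearing centre forms as a racemate and is deleted in step 13.

Step 13
Reactants: 24 the C8-phenylsulfonyl pentaene silyl ether
Product: 25 tert-butyl{[(2E,6E,10E,14E,18E)-20-(1,4-dimethoxy-3-methylnaphthalen-2-yl)-2,6,10,14,18-pentamethylicosa-2,6,10,14,18-pentaen-1-yl]oxy}dimethylsilane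
Conditions: LiEt3BH, PdCl2(dppp) (5 mol %), THF, 0 °C
Reagents that add atoms: none
Why: Palladium-catalysed hydride desulfonylation of the allylic sulfone should proceed through a π-allylpalladium that takes hydride at its less substituted terminus, so the trisubstituted E-alkene stays in place; silyl and aryl ethers are inert to LiEt3BH at 0 °C.

Step 14
Reactants: 25 the pentaprenyl silyl ether
Product: 26 (2E,6E,10E,14E,18E)-20-(1,4-dimethoxy-3-methylnaphthalen-2-yl)-2,6,10,14,18-pentamethylicosa-2,6,10,14,18-pentaen-1-ol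
Conditions: TBAF, THF, 0 °C → rt
Reagents that add atoms: none
Why: Fluoride-mediated desilylation should free the primary allylic alcohol without touching the alkenes or aryl ethers.

Step 15
Reactants: 26 the pentaprenyl ω-alcohol
Product: 27 2-[(2E,6E,10E,14E,18E)-20-bromo-3,7,11,15,19-pentamethylicosa-2,6,10,14,18-pentaen-1-yl]-1,4-dimethoxy-3-methylnaphthalene
Conditions: CBr4, PPh3, CH2Cl2, 0 °C; used without storage
Reagents that add atoms: carbon tetrabromide BrC(Br)(Br)Br
Why: Appel bromination should give the primary E-allylic bromide under neutral conditions, as in step 11.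

Step 16
Reactants: 9 (2E,7R)-1-chloro-3,7,11-trimethyldodeca-2,10-diene; 27 the pentaprenyl ω-bromide
Product: 29 1,4-dimethoxy-2-methyl-3-[(2E,6E,10E,14E,18E,22E,27R)-3,7,11,15,19,23,27,31-octamethyldotriaconta-2,6,10,14,18,22,30-heptaen-1-yl]naphthalene, via the allylbarium chloride 28 (not isolated)
Conditions: BaI2, lithium biphenylide (2 equiv), THF, rt (active barium); 9 (excess), −78 °C; then 27, THF, −78 °C, slow addition
Reagents that add atoms: none
Why: Active barium should insert into the C–Cl bond of 9 at −78 °C to give the allylbarium chloride 28, which is configurationally stable at that temperature and attacks through its less substituted α-carbon (C21′) in an SN2 displacement of the primary allylic bromide of 27 (C20′), forming the C20′–C21′ σ-bond of the 1,5-diene directly. The closest known reaction type is the α,α′-selective, geometry-retentive cross-coupling of γ,γ-disubstituted allylbarium reagents with allylic bromides, as used for squalene-type polyprenoid unions. No ring is closed and no stereocentre is formed; the C27′ centre lies well away from the reacting carbon and is untouched. The step needs α- over γ-attack on both partners, retention of the E geometry at C18′=C19′ and C22′=C23′, and cross- over homo-coupling: the large barium counter-ion and the γ,γ-disubstitution of 28 direct bond formation to the primary terminus, the unhindered CH2Br of 27 favours SN2 over SN2′, the low temperature prevents E/Z equilibration of 28, and slow addition of 27 to an excess of pre-formed 28 should suppress Wurtz homodimers. The aryl methyl ethers and isolated trisubstituted alkenes of 27 are inert to the reagent, so the full C53 skeleton with all six E-alkenes should arise in one operation.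

Step 17
Reactants: 29 the coupled hydroquinone dimethyl ether
Product: 30 2-methyl-3-[(2E,6E,10E,14E,18E,22E,27R)-3,7,11,15,19,23,27,31-octamethyldotriaconta-2,6,10,14,18,22,30-heptaen-1-yl]naphthalene-1,4-dione
Conditions: CAN, MeCN/H2O/CH2Cl2, 0 °C, short reaction time
Reagents that add atoms: water O
Why: Cerium(IV) oxidative demethylation of the 1,4-dimethoxyarene (arene radical cation, water supplies the carbonyl oxygens) should unveil the quinone; the isolated trisubstituted alkenes and the remote stereocentre are not affected at 0 °C.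

**Compound list**

1 | (S)-citronellyl bromide, (S)-8-bromo-2,6-dimethyloct-2-ene | CC(C)=CCC[C@H](C)CCBr | starting material
2 | 1-(trimethylsilyl)propyne | CC#C[Si](C)(C)C | starting material
3 | 3-lithio-1-(trimethylsilyl)propyne | [Li]CC#C[Si](C)(C)C | intermediate (not isolated)
4 | (R)-(6,10-dimethylundec-9-en-1-yn-1-yl)trimethylsilane | CC(C)=CCC[C@H](C)CCCC#C[Si](C)(C)C | intermediate (not isolated)
5 | (R)-6,10-dimethylundec-9-en-1-yne | CC(C)=CCC[C@H](C)CCCC#C | intermediate
6 | dimethyl[(1E,6R)-2,6,10-trimethylundeca-1,9-dien-1-yl]alane | CC(C)=CCC[C@H](C)CCC/C(C)=C/[Al](C)C | intermediate (not isolated)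
7 | lithium butyl(dimethyl)[(1E,6R)-2,6,10-trimethylundeca-1,9-dien-1-yl]aluminate | CC(C)=CCC[C@H](C)CCC/C(C)=C/[Al-](C)(C)CCCC.[Li+] | intermediate (not isolated)
8 | (2E,7R)-3,7,11-trimethyldodeca-2,10-dien-1-ol | CC(C)=CCC[C@H](C)CCC/C(C)=C/CO | intermediate
9 | (2E,7R)-1-chloro-3,7,11-trimethyldodeca-2,10-diene | CC(C)=CCC[C@H](C)CCC/C(C)=C/CCl | intermediate
10 | geranyl bromide | CC(C)=CCC/C(C)=C/CBr | starting material
11 | geranyl phenyl sulfone | CC(C)=CCC/C(C)=C/CS(=O)(=O)c1ccccc1 | intermediate
12 | (2E,6E)-2,6-dimethyl-8-(phenylsulfonyl)octa-2,6-dien-1-ol | OC/C(C)=C/CC/C(C)=C/CS(=O)(=O)c1ccccc1 | intermediate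
13 | tert-butyl{[(2E,6E)-2,6-dimethyl-8-(phenylsulfonyl)octa-2,6-dien-1-yl]oxy}dimethylsilane | CC(C)(C)[Si](C)(C)OC/C(C)=C/CC/C(C)=C/CS(=O)(=O)c1ccccc1 | intermediate
14 | menadione | CC1=CC(=O)c2ccccc2C1=O | starting material
15 | menadiol, 2-methylnaphthalene-1,4-diol | Cc1cc(O)c2ccccc2c1O | intermediate (not isolated)
16 | 1,4-dimethoxy-2-methylnaphthalene | COc1cc(C)c(OC)c2ccccc12 | intermediate
17 | 2-bromo-1,4-dimethoxy-3-methylnaphthalene | COc1c(Br)c(C)c(OC)c2ccccc12 | intermediate
18 | (2E,6E)-farnesyl bromide | CC(C)=CCC/C(C)=C/CC/C(C)=C/CBr | starting material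
19 | (1,4-dimethoxy-3-methylnaphthalen-2-yl)magnesium bromide | COc1c([Mg]Br)c(C)c(OC)c2ccccc12 | intermediate (not isolated)
20 | 1,4-dimethoxy-2-methyl-3-[(2E,6E)-3,7,11-trimethyldodeca-2,6,10-trien-1-yl]naphthalene | CC(C)=CCC/C(C)=C/CC/C(C)=C/Cc1c(C)c(OC)c2ccccc2c1OC | intermediate
21 | (2E,6E,10E)-12-(1,4-dimethoxy-3-methylnaphthalen-2-yl)-2,6,10-trimethyldodeca-2,6,10-trien-1-ol | OC/C(C)=C/CC/C(C)=C/CC/C(C)=C/Cc1c(C)c(OC)c2ccccc2c1OC | intermediate
22 | 2-[(2E,6E,10E)-12-bromo-3,7,11-trimethyldodeca-2,6,10-trien-1-yl]-1,4-dimethoxy-3-methylnaphthalene | BrC/C(C)=C/CC/C(C)=C/CC/C(C)=C/Cc1c(C)c(OC)c2ccccc2c1OC | intermediate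
23 | α-lithio derivative of 13 | CC(C)(C)[Si](C)(C)OC/C(C)=C/CC/C(C)=C/C([Li])S(=O)(=O)c1ccccc1 | intermediate (not isolated)
24 | tert-butyl{[(2E,6E,10E,14E,18E)-20-(1,4-dimethoxy-3-methylnaphthalen-2-yl)-2,6,10,14,18-pentamethyl-8-(phenylsulfonyl)icosa-2,6,10,14,18-pentaen-1-yl]oxy}dimethylsilane, racemic at C8 | CC(C)(C)[Si](C)(C)OC/C(C)=C/CC/C(C)=C/C(S(=O)(=O)c1ccccc1)C/C(C)=C/CC/C(C)=C/CC/C(C)=C/Cc1c(C)c(OC)c2ccccc2c1OC | intermediate
25 | tert-butyl{[(2E,6E,10E,14E,18E)-20-(1,4-dimethoxy-3-methylnaphthalen-2-yl)-2,6,10,14,18-pentamethylicosa-2,6,10,14,18-pentaen-1-yl]oxy}dimethylsilane | CC(C)(C)[Si](C)(C)OC/C(C)=C/CC/C(C)=C/CC/C(C)=C/CC/C(C)=C/CC/C(C)=C/Cc1c(C)c(OC)c2ccccc2c1OC | intermediate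
26 | (2E,6E,10E,14E,18E)-20-(1,4-dimethoxy-3-methylnaphthalen-2-yl)-2,6,10,14,18-pentamethylicosa-2,6,10,14,18-pentaen-1-ol | OC/C(C)=C/CC/C(C)=C/CC/C(C)=C/CC/C(C)=C/CC/C(C)=C/Cc1c(C)c(OC)c2ccccc2c1OC | intermediate
27 | 2-[(2E,6E,10E,14E,18E)-20-bromo-3,7,11,15,19-pentamethylicosa-2,6,10,14,18-pentaen-1-yl]-1,4-dimethoxy-3-methylnaphthalene | BrC/C(C)=C/CC/C(C)=C/CC/C(C)=C/CC/C(C)=C/CC/C(C)=C/Cc1c(C)c(OC)c2ccccc2c1OC | intermediate
28 | [(2E,7R)-3,7,11-trimethyldodeca-2,10-dien-1-yl]barium chloride | CC(C)=CCC[C@H](C)CCC/C(C)=C/C[Ba]Cl | intermediate (not isolated)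
29 | 1,4-dimethoxy-2-methyl-3-[(2E,6E,10E,14E,18E,22E,27R)-3,7,11,15,19,23,27,31-octamethyldotriaconta-2,6,10,14,18,22,30-heptaen-1-yl]naphthalene | CC(C)=CCC[C@H](C)CCC/C(C)=C/CC/C(C)=C/CC/C(C)=C/CC/C(C)=C/CC/C(C)=C/CC/C(C)=C/Cc1c(C)c(OC)c2ccccc2c1OC | intermediate
30 | 2-methyl-3-[(2E,6E,10E,14E,18E,22E,27R)-3,7,11,15,19,23,27,31-octamethyldotriaconta-2,6,10,14,18,22,30-heptaen-1-yl]naphthalene-1,4-dione (CNP0319612.1) | CC(C)=CCC[C@H](C)CCC/C(C)=C/CC/C(C)=C/CC/C(C)=C/CC/C(C)=C/CC/C(C)=C/CC/C(C)=C/CC1=C(C)C(=O)c2ccccc2C1=O | target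

**Totals and risks**

Total step count: 17. Longest linear sequence: 11 steps (menadione 14 → 30, steps 7–17).

Step 16 (key step). What may go wrong: attack through the γ-carbon of the allylbarium, SN2′ displacement on the bromide, E/Z equilibration of the organometallic if the temperature rises, or halogen–metal exchange leading to Wurtz homodimers instead of the cross-coupled chain. The fallback sets out from 9 and comes back at 29. Displacement of chloride with PhSO2Na in DMF should give (2E,7R)-3,7,11-trimethyldodeca-2,10-dien-1-yl phenyl sulfone F1. Deprotonation with n-BuLi in THF at −78 °C gives its α-lithio derivative F2, which is alkylated by 27 to the C21′-phenylsulfonyl derivative of 29 F3 (epimers at C21′, of no consequence). Palladium-catalysed hydride desulfonylation (LiEt3BH, PdCl2(dppp), THF, 0 °C) then removes the sulfone and delivers 29.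

Step 10. What may go wrong: insufficient site selectivity of the selenium-mediated ene reaction between the terminal and the two internal alkenes, and over-oxidation of the product to the enal. The fallback sets out from 20 and comes back at 21; it rebuilds the terminal alkene and so does not depend on allylic C–H selectivity. Terminal bromohydrin formation with NBS in aqueous THF at 0 °C should give (6E,10E)-3-bromo-12-(1,4-dimethoxy-3-methylnaphthalen-2-yl)-2,6,10-trimethyldodeca-6,10-dien-2-ol F4. K2CO3 in MeOH closes it to 2-[(2E,6E)-9-(3,3-dimethyloxiran-2-yl)-3,7-dimethylnona-2,6-dien-1-yl]-1,4-dimethoxy-3-methylnaphthalene F5. Periodic acid cleavage gives (4E,8E)-10-(1,4-dimethoxy-3-methylnaphthalen-2-yl)-4,8-dimethyldeca-4,8-dienal F6. E-selective Wittig olefination with ethyl 2-(triphenylphosphoranylidene)propanoate gives ethyl (2E,6E,10E)-12-(1,4-dimethoxy-3-methylnaphthalen-2-yl)-2,6,10-trimethyldodeca-2,6,10-trienoate F7, and DIBAL-H reduction at −78 °C gives 21.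

Step 13. What may go wrong: hydride delivery to the more substituted terminus of the π-allylpalladium intermediate, which moves the alkene out of position, or isomerisation of the neighbouring E-alkene. The fallback sets out from 22 and comes back at 25; it avoids the sulfone altogether. Commercial geranyl chloride is oxidised with SeO2/t-BuOOH to (2E,6E)-8-chloro-2,6-dimethylocta-2,6-dien-1-ol F8 and silylated (TBSCl, imidazole) to tert-butyl{[(2E,6E)-8-chloro-2,6-dimethylocta-2,6-dien-1-yl]oxy}dimethylsilane F9. Active barium at −78 °C converts F9 into [(2E,6E)-8-(tert-butyldimethylsilyloxy)-3,7-dimethylocta-2,6-dien-1-yl]barium chloride F10, whose α,α′-selective coupling with 22 at −78 °C should give 25 directly.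

**Further compounds**

F1 | step 16 | (2E,7R)-3,7,11-trimethyldodeca-2,10-dien-1-yl phenyl sulfone | CC(C)=CCC[C@H](C)CCC/C(C)=C/CS(=O)(=O)c1ccccc1
F2 | step 16 | α-lithio derivative of F1 | CC(C)=CCC[C@H](C)CCC/C(C)=C/C([Li])S(=O)(=O)c1ccccc1
F3 | step 16 | C21′-phenylsulfonyl derivative of 29 (epimers at C21′) | CC(C)=CCC[C@H](C)CCC/C(C)=C/C(S(=O)(=O)c1ccccc1)C/C(C)=C/CC/C(C)=C/CC/C(C)=C/CC/C(C)=C/CC/C(C)=C/Cc1c(C)c(OC)c2ccccc2c1OC
F4 | step 10 | (6E,10E)-3-bromo-12-(1,4-dimethoxy-3-methylnaphthalen-2-yl)-2,6,10-trimethyldodeca-6,10-dien-2-ol (racemic) | CC(C)(O)C(Br)CC/C(C)=C/CC/C(C)=C/Cc1c(C)c(OC)c2ccccc2c1OC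
F5 | step 10 | 2-[(2E,6E)-9-(3,3-dimethyloxiran-2-yl)-3,7-dimethylnona-2,6-dien-1-yl]-1,4-dimethoxy-3-methylnaphthalene (racemic) | CC1(C)OC1CC/C(C)=C/CC/C(C)=C/Cc1c(C)c(OC)c2ccccc2c1OC
F6 | step 10 | (4E,8E)-10-(1,4-dimethoxy-3-methylnaphthalen-2-yl)-4,8-dimethyldeca-4,8-dienal | O=CCC/C(C)=C/CC/C(C)=C/Cc1c(C)c(OC)c2ccccc2c1OC
F7 | step 10 | ethyl (2E,6E,10E)-12-(1,4-dimethoxy-3-methylnaphthalen-2-yl)-2,6,10-trimethyldodeca-2,6,10-trienoate | CCOC(=O)/C(C)=C/CC/C(C)=C/CC/C(C)=C/Cc1c(C)c(OC)c2ccccc2c1OC
F8 | step 13 | (2E,6E)-8-chloro-2,6-dimethylocta-2,6-dien-1-ol | OC/C(C)=C/CC/C(C)=C/CCl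
F9 | step 13 | tert-butyl{[(2E,6E)-8-chloro-2,6-dimethylocta-2,6-dien-1-yl]oxy}dimethylsilane | CC(C)(C)[Si](C)(C)OC/C(C)=C/CC/C(C)=C/CCl
F10 | step 13 | [(2E,6E)-8-(tert-butyldimethylsilyloxy)-3,7-dimethylocta-2,6-dien-1-yl]barium chloride | CC(C)(C)[Si](C)(C)OC/C(C)=C/CC/C(C)=C/C[Ba]Cl
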